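**Plan**

- Flavone numbering (O1, C2–C4, C4a, C5–C8, C8a) is used throughout. Ring A is a 5,7-resorcinol whose methoxy-bearing C8 sits next to C8a–O1, so C8 can be the methoxymethyl carbon on a 4-pyranone, made acidic through the C4 carbonyl. The first cut is therefore C7–C8 (intramolecular Claisen), leaving a pyranone (ring C) with C5–C6–C7 as a β-keto ester on C4a.
- Further cuts: C5–C6 (acylation of a malonate half ester), then C4–C4a and O1–C2 of the pyranone (C-acylation of a β-keto ester by an arylpropynoyl chloride, then oxa-Michael closure), then the alkyne–carboxyl bond.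
- Forward: ring B is bought as the arylacetylene, ring C is built in step 3, the side chain is extended in steps 4–5, and ring A closes last in step 6.
- Stereochemistry: the target has no stereocentre or other stereogenic element, so nothing has to be set. The one sp3 centre formed on the way (C8 of the ring-closed keto tautomer) is erased by aromatisation.

Key step: step 6

Remark: metal salts of numbered compounds (acetylide, enolates, carboxylates, phenoxides) are treated as the same compound as the neutral form and carry no number of their own.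

**Route**

Step 1
Reactants: 1 5-ethynyl-1,2,3-trimethoxybenzene
Product: 2 3-(3,4,5-trimethoxyphenyl)prop-2-ynoic acid
Conditions: n-BuLi (1.05 equiv), THF, −78 °C; CO2 (g), −78 °C → rt; 1 M HCl
Reagents that add atoms: carbon dioxide, O=C=O
Why: Deprotonation of the terminal alkyne and carboxylation of the lithium acetylide is a standard route to arylpropiolic acids, and at −78 °C the acetylenic C–H is removed far faster than any ring position is lithiated.

Step 2
Reactants: 2 3-(3,4,5-trimethoxyphenyl)prop-2-ynoic acid
Product: 3 3-(3,4,5-trimethoxyphenyl)prop-2-ynoyl chloride (used crude after evaporation)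
Conditions: (COCl)2 (1.3 equiv), DMF (cat.), CH2Cl2, 0 °C → rt
Reagents that add atoms: oxalyl chloride, O=C(Cl)C(=O)Cl
Why: Vilsmeier-catalysed acid chloride formation at or below room temperature should convert the acid cleanly without addition of HCl across the triple bond.

Step 3
Reactants: 3 3-(3,4,5-trimethoxyphenyl)prop-2-ynoyl chloride; 4 methyl 4-methoxy-3-oxobutanoate
Product: 6 methyl 2-(methoxymethyl)-4-oxo-6-(3,4,5-trimethoxyphenyl)-4H-pyran-3-carboxylate, via acyclic ynone triketo ester 5 (not isolated)
Conditions: MgCl2 (1.1 equiv), pyridine (2.2 equiv), CH2Cl2, 0 °C → rt; then DMAP (0.2 equiv), 40 °C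
Reagents that add atoms: none
Why: Soft enolisation with MgCl2/pyridine directs acylation to the central carbon of the β-keto ester (C-acylation of a magnesium chelate), and the enolised ketone oxygen of 5 then adds to the electrophilic β-carbon of the ynone in a 6-endo-dig oxa-Michael closure, the known route from alkynoyl chlorides and 1,3-dicarbonyl compounds to 4-pyranones.

Step 4
Reactants: 6 methyl 2-(methoxymethyl)-4-oxo-6-(3,4,5-trimethoxyphenyl)-4H-pyran-3-carboxylate
Product: 8 2-(methoxymethyl)-4-oxo-6-(3,4,5-trimethoxyphenyl)-4H-pyran-3-carboxylic acid, via trimethylstannyl ester 7 (not isolated)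
Conditions: Me3SnOH (5 equiv), 1,2-dichloroethane, 80 °C; then 1 M HCl wash
Reagents that add atoms: trimethyltin hydroxide, C[Sn](C)(C)O (Me3Sn in 7, one carboxyl oxygen in 8)
Why: Trimethyltin hydroxide cleaves methyl esters under neutral, aprotic conditions (mild ester hydrolysis), which should spare the pyranone from the ring opening that aqueous hydroxide causes; the acid wash releases the acid from 7.

Step 5
Reactants: 8 2-(methoxymethyl)-4-oxo-6-(3,4,5-trimethoxyphenyl)-4H-pyran-3-carboxylic acid
Product: 11 methyl 3-[2-(methoxymethyl)-4-oxo-6-(3,4,5-trimethoxyphenyl)-4H-pyran-3-yl]-3-oxopropanoate, via acyl imidazole 9 (not isolated), via acylmalonic half ester 10 (not isolated)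
Conditions: CDI (1.2 equiv), THF, rt; then KO2CCH2CO2Me (2 equiv), MgCl2 (2 equiv), Et3N (2.5 equiv), THF–MeCN, rt → 45 °C; 1 M HCl
Reagents that add atoms: potassium methyl malonate, COC(=O)CC(=O)[O-].[K+] (N,N'-carbonyldiimidazole, O=C(n1ccnc1)n1ccnc1, supplies the imidazolyl group of 9 only)
Why: In this Masamune–Brooks homologation the acyl imidazole 9 C-acylates the magnesium enolate of the malonate half ester and the adduct 10 loses CO2, so the β-keto ester forms under near-neutral conditions that touch neither the pyranone nor the methoxymethyl C–H.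

Step 6
Reactants: 11 methyl 3-[2-(methoxymethyl)-4-oxo-6-(3,4,5-trimethoxyphenyl)-4H-pyran-3-yl]-3-oxopropanoate
Product: 13 5,7-dihydroxy-8-methoxy-2-(3,4,5-trimethoxyphenyl)-4H-chromen-4-one (3',4',5'-trimethoxywogonin), via ring-closed keto tautomer 12 (not isolated)
Conditions: KHMDS (3.3 equiv), THF (0.02 M), −78 °C → rt; then 1 M HCl
Reagents that add atoms: none
Why: The first equivalent of KHMDS gives the potassium enolate of the β-keto ester and the second removes a proton from the methoxymethyl group, the only remaining acidic C–H, to give a pyranone dienolate whose exocyclic γ-carbon adds to the ester carbonyl; loss of methoxide gives 12, which is deprotonated at C8 and so aromatises to the dipotassium resorcinolate that the acid work-up turns into 13. The closest known reaction type is the Dieckmann-type (intramolecular Claisen) aromatisation of pyranone-masked polyketide chains to resorcinols through a laterally metallated 2-alkyl-4-pyranone. Ring A closes in the 6-exo-trig mode by forming the C7–C8 bond. No stereocentre is created in 13; the sp3 centre at C8 of 12 is racemic and disappears on enolisation. The step needs attack on the ester in preference to intermolecular condensation or addition to the pyranone, and the substrate secures this because the six-membered closure is the only intramolecular C–C bond formation that avoids a four-membered ring, the enolate masks the C5 ketone, the silazide base is non-nucleophilic and the solution is dilute. The keto ester enolate must also reach the geometry with the ester carbon cis to the pyranone, which the loosely bound potassium counter-ion and warming to room temperature should allow, the irreversible aromatisation then draining the equilibrium.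

**Compound list**

1 | 5-ethynyl-1,2,3-trimethoxybenzene | C#Cc1cc(OC)c(OC)c(OC)c1 | starting material
2 | 3-(3,4,5-trimethoxyphenyl)prop-2-ynoic acid | OC(=O)C#Cc1cc(OC)c(OC)c(OC)c1 | intermediate
3 | 3-(3,4,5-trimethoxyphenyl)prop-2-ynoyl chloride | ClC(=O)C#Cc1cc(OC)c(OC)c(OC)c1 | intermediate
4 | methyl 4-methoxy-3-oxobutanoate | COCC(=O)CC(=O)OC | starting material
5 | methyl 2-(2-methoxyacetyl)-3-oxo-5-(3,4,5-trimethoxyphenyl)pent-4-ynoate (keto form drawn; enolised, C2 configurationally labile) | COCC(=O)C(C(=O)OC)C(=O)C#Cc1cc(OC)c(OC)c(OC)c1 | intermediate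
6 | methyl 2-(methoxymethyl)-4-oxo-6-(3,4,5-trimethoxyphenyl)-4H-pyran-3-carboxylate | COCc1oc(-c2cc(OC)c(OC)c(OC)c2)cc(=O)c1C(=O)OC | intermediate
7 | trimethylstannyl 2-(methoxymethyl)-4-oxo-6-(3,4,5-trimethoxyphenyl)-4H-pyran-3-carboxylate | COCc1oc(-c2cc(OC)c(OC)c(OC)c2)cc(=O)c1C(=O)O[Sn](C)(C)C | intermediate
8 | 2-(methoxymethyl)-4-oxo-6-(3,4,5-trimethoxyphenyl)-4H-pyran-3-carboxylic acid | COCc1oc(-c2cc(OC)c(OC)c(OC)c2)cc(=O)c1C(=O)O | intermediate
9 | 3-(1H-imidazol-1-ylcarbonyl)-2-(methoxymethyl)-6-(3,4,5-trimethoxyphenyl)-4H-pyran-4-one | COCc1oc(-c2cc(OC)c(OC)c(OC)c2)cc(=O)c1C(=O)n1ccnc1 | intermediate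
10 | 2-(methoxycarbonyl)-3-[2-(methoxymethyl)-4-oxo-6-(3,4,5-trimethoxyphenyl)-4H-pyran-3-yl]-3-oxopropanoic acid (racemic, labile centre) | COCc1oc(-c2cc(OC)c(OC)c(OC)c2)cc(=O)c1C(=O)C(C(=O)O)C(=O)OC | intermediate
11 | methyl 3-[2-(methoxymethyl)-4-oxo-6-(3,4,5-trimethoxyphenyl)-4H-pyran-3-yl]-3-oxopropanoate | COCc1oc(-c2cc(OC)c(OC)c(OC)c2)cc(=O)c1C(=O)CC(=O)OC | intermediate
12 | 5-hydroxy-8-methoxy-2-(3,4,5-trimethoxyphenyl)-8H-chromene-4,7-dione (racemic at C8, transient) | COC1C(=O)C=C(O)c2c1oc(-c1cc(OC)c(OC)c(OC)c1)cc2=O | intermediate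
13 | 5,7-dihydroxy-8-methoxy-2-(3,4,5-trimethoxyphenyl)-4H-chromen-4-one (3',4',5'-trimethoxywogonin; achiral) | COc1cc(-c2cc(=O)c3c(O)cc(O)c(OC)c3o2)cc(OC)c1OC | target

**Step count and risks**

Total steps: 6. Longest linear sequence: 6 steps (1 → 13); keto ester 4 is bought and enters at step 3.

Steps most likely to fail:

Step 6. The ring closure may stall because the ester is deactivated as part of the keto ester enolate and is held away from the carbanion in the chelated enolate geometry, so that intermolecular condensation or base-induced breakdown of the pyranone takes over. The fallback sets out from 11. O-Methylation of the keto ester enol (HC(OMe)3, cat. H2SO4, MeOH, rt) should give methyl (E)-3-methoxy-3-[2-(methoxymethyl)-4-oxo-6-(3,4,5-trimethoxyphenyl)-4H-pyran-3-yl]acrylate F1, in which the ester is fixed cis to the pyranone and can no longer be enolised. One equivalent of LiHMDS (THF, −78 → 0 °C) should then generate only the methoxymethyl-derived dienolate, and the same C7–C8 Claisen closure with loss of methanol should give 7-hydroxy-5,8-dimethoxy-2-(3,4,5-trimethoxyphenyl)-4H-chromen-4-one F2. Chelation-directed cleavage of the 5-methyl ether peri to the C4 carbonyl (BCl3, CH2Cl2, −78 → 0 °C) comes back to the route at 13.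

Step 3. The ynoyl chloride may suffer conjugate addition by pyridine or by the enolate, or the acylated intermediate may close through the ester oxygen or in the 5-exo mode, so that little pyranone forms. The fallback sets out from 2. Hydrochlorination (LiCl, AcOH, 80 °C) should give (Z)-3-chloro-3-(3,4,5-trimethoxyphenyl)acrylic acid F3, which oxalyl chloride (cat. DMF, CH2Cl2) should convert into (Z)-3-chloro-3-(3,4,5-trimethoxyphenyl)acryloyl chloride F4. C-Acylation of 4 under the MgCl2/pyridine conditions should give methyl (Z)-5-chloro-2-(2-methoxyacetyl)-3-oxo-5-(3,4,5-trimethoxyphenyl)pent-4-enoate F5. On addition of Et3N this should close by intramolecular addition–elimination at the chlorine-bearing carbon, a closure with no 5-exo alternative, and so come back to the route at 6.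

Step 4. The tin hydroxide may add to the pyranone with ring opening, or the flanked ester may resist cleavage until decarboxylation or degradation sets in. The fallback sets out from 4. Transesterification with benzyl alcohol (toluene, reflux, cat. DMAP, methanol distilled off) should give benzyl 4-methoxy-3-oxobutanoate F6. Acylation with 3 and ring closure under the conditions of step 3 should lead, through benzyl 2-(2-methoxyacetyl)-3-oxo-5-(3,4,5-trimethoxyphenyl)pent-4-ynoate F7, to benzyl 2-(methoxymethyl)-4-oxo-6-(3,4,5-trimethoxyphenyl)-4H-pyran-3-carboxylate F8. Hydrogenolysis (H2, Pd/C, EtOAc, rt) should free the acid under neutral conditions and come back to the route at 8.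

**Further compounds**

F1 | step 6 | methyl (E)-3-methoxy-3-[2-(methoxymethyl)-4-oxo-6-(3,4,5-trimethoxyphenyl)-4H-pyran-3-yl]acrylate | CO/C(=C/C(=O)OC)c1c(COC)oc(-c2cc(OC)c(OC)c(OC)c2)cc1=O
F2 | step 6 | 7-hydroxy-5,8-dimethoxy-2-(3,4,5-trimethoxyphenyl)-4H-chromen-4-one | COc1cc(-c2cc(=O)c3c(OC)cc(O)c(OC)c3o2)cc(OC)c1OC
F3 | step 3 | (Z)-3-chloro-3-(3,4,5-trimethoxyphenyl)acrylic acid | OC(=O)/C=C(\Cl)c1cc(OC)c(OC)c(OC)c1
F4 | step 3 | (Z)-3-chloro-3-(3,4,5-trimethoxyphenyl)acryloyl chloride | ClC(=O)/C=C(\Cl)c1cc(OC)c(OC)c(OC)c1
F5 | step 3 | methyl (Z)-5-chloro-2-(2-methoxyacetyl)-3-oxo-5-(3,4,5-trimethoxyphenyl)pent-4-enoate (keto form drawn; C2 labile) | COCC(=O)C(C(=O)OC)C(=O)/C=C(\Cl)c1cc(OC)c(OC)c(OC)c1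
F6 | step 4 | benzyl 4-methoxy-3-oxobutanoate | COCC(=O)CC(=O)OCc1ccccc1
F7 | step 4 | benzyl 2-(2-methoxyacetyl)-3-oxo-5-(3,4,5-trimethoxyphenyl)pent-4-ynoate (keto form drawn; C2 labile) | COCC(=O)C(C(=O)OCc1ccccc1)C(=O)C#Cc1cc(OC)c(OC)c(OC)c1
F8 | step 4 | benzyl 2-(methoxymethyl)-4-oxo-6-(3,4,5-trimethoxyphenyl)-4H-pyran-3-carboxylate | COCc1oc(-c2cc(OC)c(OC)c(OC)c2)cc(=O)c1C(=O)OCc1ccccc1
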